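## Structural features

The target is a 2,3-dihydro-1-benzofuran: a benzene ring (ring A, C3a–C7a) fused to a five-membered ring made of O1, C2 and C3. Ring A carries a hydroxyl at C6 and a 2-(4-hydroxyphenyl)ethyl chain at C4; C2 carries a 4-hydroxyphenyl group and C3 a 3,5-dihydroxyphenyl group. C2 and C3 are adjacent stereocentres of configuration 2S,3R with the two aryl groups cis, the more strained diastereomer; the C4 chain lies peri to C3 and adds to the crowding there. All five oxygens are free phenols, sensitive to air and base. The C2–O1 bond is a para-hydroxybenzylic aryl ether: it can ionise under acid, open to a quinone methide under base (both epimerise C2 towards the trans series), and be cleaved by hydrogenolysis. The real difficulty is to set the cis C2/C3 pair at a benzylic carbon, C3, that finally bears only hydrogen and offers no handle, and then to keep it through deprotection. The key step exploits the fact that C3 is bonded to C3a of ring A, to the resorcinol ring and to C2: this triad results when the fused arene carbon of a 2,3-diaryl-2H-chromene shifts from C4 to C3, and the expelled ring carbon then fills the fourth valence of C3 as a masked formyl group that can be exchanged for hydrogen with retention. The 4-arylethyl/6-oxy pattern of ring A is the resorcinol ring of dihydroresveratrol, so the whole bibenzyl unit can be bought.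

## Logic of the disconnections

17 back to 15 (through 16): four O–CH2Ph bonds and one O–acetyl bond are reconnected. The phenols must be masked against hydride, Lewis acid, trivalent iodine and hot rhodium. Benzyl ethers are chosen because the target has no other reducible group and they leave under neutral hydrogen. The single acetate sits on the C2 aryl ring because an acyloxy group, unlike an alkoxy group, does not stabilise a cation at C2. The gain is a neutral, fully protected intermediate. The forward demand is debenzylation that spares the benzylic C2–O1 bond and an acetate cleavage mild enough not to epimerise C2.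

15 back to 14: the C3–H bond is replaced by a C3–CHO bond. C3 becomes a quaternary centre that cannot epimerise, and the stereochemical task changes from delivering a hydrogen to placing a carbon. The forward step must remove CO with retention at C3 and without β-hydride loss towards the aromatic benzofuran.

14 back to 13: the formyl group is masked as its dimethyl acetal (two C–O bonds), the form in which this carbon leaves the ring contraction. The forward demand is hydrolysis of a hindered acetal without acid ionisation of C2–O1.

13 back to 12: the C3–C3a bond is cut, C3a is rejoined to the acetal carbon and the two methoxy groups are removed, which expands the dihydrofuran to a 2H-pyran with a C3=C4 double bond. The cut is made here because a 1,2-shift of the electron-rich ring A carbon is the one event that makes C3–C3a and the C3 configuration together, relayed from C2. The gain is one stereocentre instead of two, no quaternary carbon, and a flat 3-aryl benzopyran that comes from a condensation. The forward step must add the iodine electrophile at C3 on the face away from the C2 aryl, methanol at C4, and shift C4a with inversion at C3. It must do so faster than hydride loss from C2, methoxy participation or shift of the C2 aryl.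

12 back to 9 and 10 (through 11): the C2–aryl bond is cut. In 9, C2 is at the acetal oxidation level, so the aryl group can enter as a boron nucleophile on the derived benzopyrylium ion under a chiral catalyst. The gain is a core without a fixed stereocentre and a commercial boronic acid. The demand is face control next to the C3 aryl and attack at C2 rather than C4.

9 back to 7 (through 8): the C2–OEt and C2–H bonds are replaced by the lactone carbonyl. The lactone is the robust, directly accessible form of the heterocycle. The demand is a partial reduction that stops at the lactol.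

7 back to 3 and 6: the C3=C4 double bond and the O1–C2 acyl bond are cut. This separates the molecule into a salicylaldehyde that carries ring A with its chain and an arylacetic acid that carries the resorcinol ring. The demand is a condensation at a di-ortho-substituted aldehyde and a single free hydroxyl ortho to the formyl group in 3.

6 back to 4 (through 5), 3 back to 2, and 2 back to 1: O–benzyl bonds are cut in 6 and 3, then the aryl–CHO bond of 2. Compound 1 already contains the complete bibenzyl with the right oxygen pattern. The demands are benzylation of the two non-chelated phenols only, and formylation of the resorcinol ring ortho to the chain and para to a hydroxyl.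

## Other disconnections considered

Alternative 1: The cut dismantles ring A along C3a–C7a, C4–C5 and C6–C7. It leaves the ynol-ether 1,6-diyne A2 (tether O1–C2–C3, both stereocentres already present) and ethynylboronic acid pinacol ester A3.
- Forward key step: a [2+2+2] cyclotrimerisation of A2 with A3 under a cationic monovalent rhodium catalyst such as [Rh(cod)2]BF4 with a bisphosphine, or under Cp*RuCl(cod), to the 6-boryl dihydrobenzofuran A1. This closes the furan and the benzene ring together; C–B oxidation and hydrogenolysis would follow.
- In its favour: the most substituted ring is made last and convergently; the tether fixes where O1, C3 and the chain end up; the boron marks C6 for the phenol; no stereocentre is formed or endangered in the key step.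
- Against it here: A2 is a terminal alkynyl ether of a secondary benzylic alcohol, a class made under strongly basic conditions and prone to lose ketene on warming. Its two adjacent benzylic centres, one of them propargylic and acidic, must be set beforehand in an open chain. The position of boron (C6, not C5) rests only on the steric bias of the chain-bearing alkyne terminus. The bibenzyl unit that compound 1 supplies ready-made has to be assembled.
- Comparison: on mechanistic safety of the key step Alternative 1 is the equal or the better of the chosen plan, since it involves no cation next to C2 and no migratory competition. On structural fit the chosen plan is better, because ring A, its substituents and the 3-aryl benzopyran come from 1 and one condensation. On step economy the chosen plan (ten steps) should be shorter: A2 alone is estimated at eight or more steps, and two more follow A1.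

Alternative 2: The cut is made at C2–C3 and O1–C7a at the lactone oxidation level, with ring A removed altogether. It leaves (E)-3-[3,5-bis(benzyloxy)phenyl]acrylaldehyde A5 and 4-(benzyloxy)benzaldehyde A6.
- Forward key step: a chiral triazolylidene carbene converts A5 into a homoenolate, whose β-carbon adds to A6; the alkoxide then closes on the acyl azolium to the cis-lactone A4. Ring A would afterwards have to be annulated onto the lactone carbonyl (future C7a) and its α-CH2 (future C3a).
- In its favour: one catalytic step from two simple aldehydes creates both stereocentres, and this annulation type tends to favour the cis lactone. In steps needed to reach the C2/C3 pair it is better than the chosen plan (one step against seven).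
- Against it here: enantiocontrol of homoenolate additions to unactivated aryl aldehydes is generally modest. The lactone carbonyl must become an aromatic C–O carbon, with a phenethyl and an oxygen placed meta on the new ring. That calls for several acylation and dehydrative aromatisation steps under basic or acidic conditions, in which the C3 stereocentre next to the enolisable α-carbon can be lost by double-bond migration into the ring. Compound 1 cannot be used.
- Comparison: on the key step itself Alternative 2 is the equal or the better in brevity and in catalyst control of both centres. On structure and overall step economy the chosen plan is better, because the arene annulation after A4 is estimated at six or more steps of uncertain stereochemical safety.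

Alternative 3: The cut is C2–C3 alone. It leads back to the diaryl ketone hydrazone A8, which carries an ortho O–CH2Ar group.
- Forward key step: oxidation of A8 with MnO2 to the diaryldiazomethane A9, then a chiral divalent rhodium carboxylate of the Rh2(PTAD)4 type inserts the donor/donor carbene into the ortho O–CH2Ar C–H bond. This forms C2–C3 and closes the dihydrofuran to the penta-O-benzyl ether A7.
- In its favour: this insertion is an established entry to cis-2,3-diaryl dihydrobenzofurans, with both centres set by the catalyst. No extra carbon has to be removed. A8 should be reachable from compound 3 in four steps, about eight steps to the target in all.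
- Against it here: the ketone is flanked by two ortho substituents, so hydrazone formation is hindered. The ortho phenethyl chain offers a competing benzylic 1,5 C–H insertion towards an indane. Diaryl diazo compounds can dimerise to azines.
- Comparison: on precedent for the product class and on step economy Alternative 3 is the better of the two plans. On mechanism it is the equal or the better, since two stereocentres are set in one catalyst-controlled event. The chosen plan is preferred only on structural grounds: it avoids the competition from the ortho chain and the di-ortho ketone, and it fixes C3 by a stereospecific shift from a C2 centre set under milder catalysis. Alternative 3 is therefore kept as the fallback for step 7.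

Key step: step 7

Remarks on the chemistry (before the steps):
- Structure check: the target is cis-(2S,3R). The chromene 12 must be 2R, and 13 and 14 are 2R,3S. The change of letters between 14 and 15 is only a change of CIP priorities; no substituent moves. The structures of the plan were found mutually consistent; none needed correction.
- Design change to the chromene: a 4-alkoxyphenyl group at C2 (uniform benzyl protection) would strongly stabilise a cation at C2. That favours hydride loss to the benzopyrylium ion, ionisation of C2–O1 (racemisation of 12, epimerisation of 13 and 14 under acid) and shift of the C2 aryl instead of ring A. The C2 aryl therefore carries an acetate, which is removed last under nearly neutral conditions.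
- Hydride reduction of the coumarin gives a lactol, so the 2-ethoxy acetal needs an added acetalisation; it is run on the crude lactol in step 5.
- Assumption: the sense of induction in step 6 for this 3-aryl acetal cannot be predicted with confidence. The enantiomer of the tartaric-acid-derived catalyst (both are available) is chosen after a test reaction so that C2 of 12 is R.
- Assumption: 4-acetoxyphenylboronic acid (10) is treated as a commercial compound.

## Route

Step 1
Reactants: 1 dihydroresveratrol (5-[2-(4-hydroxyphenyl)ethyl]benzene-1,3-diol)
Product: 2 2,4-dihydroxy-6-[2-(4-hydroxyphenyl)ethyl]benzaldehyde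
Conditions: POCl3 (1.2 equiv), DMF, MeCN, 0 °C to rt; then H2O, 50 °C
Reagents that add atoms: N,N-dimethylformamide, CN(C)C=O (formyl carbon); water, O (carbonyl oxygen)
Why: Vilsmeier–Haack formylation; the resorcinol ring is far more nucleophilic than the monophenol ring, and 5-alkylresorcinols react at the position ortho to the chain and para to a hydroxyl, which is the one needed.

Step 2
Reactants: 2 2,4-dihydroxy-6-[2-(4-hydroxyphenyl)ethyl]benzaldehyde
Product: 3 4-(benzyloxy)-6-{2-[4-(benzyloxy)phenyl]ethyl}-2-hydroxybenzaldehyde
Conditions: BnBr (2.1 equiv), K2CO3 (2.2 equiv), acetone, rt to 45 °C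
Reagents that add atoms: benzyl bromide, BrCc1ccccc1
Why: Williamson etherification; the hydroxyl ortho to the formyl group is hydrogen-bonded and its phenoxide is the least nucleophilic, so with two equivalents the two unchelated phenols should react first.

Step 3
Reactants: 4 (3,5-dihydroxyphenyl)acetic acid
Product: 6 [3,5-bis(benzyloxy)phenyl]acetic acid, via benzyl ester 5 (not isolated)
Conditions: BnBr (3.3 equiv), K2CO3, DMF, 60 °C; then NaOH, MeOH–H2O, 60 °C; HCl (aq)
Reagents that add atoms: benzyl bromide, BrCc1ccccc1; sodium hydroxide, [Na+].[OH-]
Why: Exhaustive Williamson benzylation (both phenols and the carboxylate) followed by saponification of the benzyl ester in the same pot; benzyl aryl ethers are inert to hydroxide.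

Step 4
Reactants: 3 4-(benzyloxy)-6-{2-[4-(benzyloxy)phenyl]ethyl}-2-hydroxybenzaldehyde; 6 [3,5-bis(benzyloxy)phenyl]acetic acid
Product: 7 7-(benzyloxy)-3-[3,5-bis(benzyloxy)phenyl]-5-{2-[4-(benzyloxy)phenyl]ethyl}-2H-chromen-2-one
Conditions: Ac2O, Et3N, 110 °C
Reagents that add atoms: none
Why: Perkin (Oglialoro) condensation: the mixed anhydride of 6 acylates the free phenol, and intramolecular aldol-type condensation with dehydration gives the 3-arylcoumarin; benzyl ethers are stable to these conditions.

Step 5
Reactants: 7 7-(benzyloxy)-3-[3,5-bis(benzyloxy)phenyl]-5-{2-[4-(benzyloxy)phenyl]ethyl}-2H-chromen-2-one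
Product: 9 7-(benzyloxy)-3-[3,5-bis(benzyloxy)phenyl]-5-{2-[4-(benzyloxy)phenyl]ethyl}-2-ethoxy-2H-chromene (racemic), via lactol 8 (not isolated)
Conditions: i-Bu2AlH (1.15 equiv), CH2Cl2, −78 °C; aq. potassium sodium tartrate; then EtOH, PPTS (cat.), CH2Cl2, rt
Reagents that add atoms: ethanol, CCO
Why: Partial lactone reduction at low temperature stops at the tetrahedral aluminate and gives the lactol on work-up; mild acid then exchanges OH for OEt through the stabilised benzopyrylium ion (acetalisation), and the C2 configuration of 9 is irrelevant because it is erased in step 6.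

Step 6
Reactants: 9 7-(benzyloxy)-3-[3,5-bis(benzyloxy)phenyl]-5-{2-[4-(benzyloxy)phenyl]ethyl}-2-ethoxy-2H-chromene (racemic); 10 4-acetoxyphenylboronic acid
Product: 12 4-[(2R)-7-(benzyloxy)-3-[3,5-bis(benzyloxy)phenyl]-5-{2-[4-(benzyloxy)phenyl]ethyl}-2H-chromen-2-yl]phenyl acetate, via diethyl boronate 11 (not isolated)
Conditions: 10, EtOH, 4 Å MS, toluene, rt, then evaporation; 9, chiral tartaric acid monoamide catalyst (10 mol %), Yb(OTf)3 (5 mol %), EtOAc, −20 to 4 °C
Reagents that add atoms: none
Why: Catalytic enantioselective boronate addition to a chromene acetal (Petasis-type aryl transfer to the benzopyrylium ion under combined chiral Brønsted acid and Lewis acid catalysis); the chiral hydroxy acid bound to boron delivers the aryl group to one face of C2, and the catalyst antipode is chosen to give 2R. The acetoxy group keeps the product from re-ionising or giving up hydride to the cation.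

Step 7
Reactants: 12 4-[(2R)-7-(benzyloxy)-3-[3,5-bis(benzyloxy)phenyl]-5-{2-[4-(benzyloxy)phenyl]ethyl}-2H-chromen-2-yl]phenyl acetate
Product: 13 4-[(2R,3S)-6-(benzyloxy)-3-[3,5-bis(benzyloxy)phenyl]-4-{2-[4-(benzyloxy)phenyl]ethyl}-3-(dimethoxymethyl)-2,3-dihydro-1-benzofuran-2-yl]phenyl acetate (C2 aryl and C3 aryl cis)
Conditions: PhI(OH)OTs (1.15 equiv), MeOH–CH2Cl2 (3:1), −40 to −10 °C; NaHCO3 (aq)
Reagents that add atoms: methanol, CO
Why: The electrophilic λ3-iodane attacks C3, the alkene carbon β to the oxygen-rich ring A, on the face away from the C2 aryl, which A(1,2) strain with the C3 aryl holds pseudoaxial; the charge developing at C4 is a quinone-methide-type benzylic cation and is captured by methanol. With the phenyliodonio group pseudoequatorial, the C4–C4a bond lies antiperiplanar to C3–I, and C4a shifts to C3 through a bridged arenium ion as iodobenzene leaves; the C4 methoxy lone pair turns the old ring carbon into an oxocarbenium ion, which a second methanol converts into the dimethyl acetal. The closest known reaction type is the oxidative ring contraction of 2H-chromenes and 1,2-dihydronaphthalenes by trivalent iodine or trivalent thallium in methanol, together with the stilbene to diarylacetaldehyde acetal rearrangement by the same reagent. The dihydrofuran ring is not closed by a cyclisation that Baldwin's rules would classify: it arises by contraction of the pyran, the only bond-forming event being attack of the arene ipso carbon on C3 in a three-membered bridged transition state. The new quaternary stereocentre C3 is controlled by C2: anti addition of iodine followed by invertive displacement by C4a places the resorcinol ring cis to the C2 aryl and the acetal carbon trans, provided the shift is concerted with C–I cleavage. The step needs attack at C3 and not C4 (secured by the ortho and para oxygen donors of ring A), contraction in preference to methoxy participation or shift of the C2 aryl (favoured by the high migratory aptitude of ring A and by the acetoxy group, which makes the C2 aryl a poor migrating group), and addition faster than hydride loss from C2 (low temperature, acyloxy in place of alkoxy on the C2 aryl).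

Step 8
Reactants: 13 4-[(2R,3S)-6-(benzyloxy)-3-[3,5-bis(benzyloxy)phenyl]-4-{2-[4-(benzyloxy)phenyl]ethyl}-3-(dimethoxymethyl)-2,3-dihydro-1-benzofuran-2-yl]phenyl acetate
Product: 14 4-[(2R,3S)-6-(benzyloxy)-3-[3,5-bis(benzyloxy)phenyl]-4-{2-[4-(benzyloxy)phenyl]ethyl}-3-formyl-2,3-dihydro-1-benzofuran-2-yl]phenyl acetate
Conditions: TFA, H2O, CH2Cl2, 0 °C to rt
Reagents that add atoms: water, O
Why: Acid-catalysed acetal hydrolysis; the aldehyde has no α-hydrogen, so neither epimerisation nor β-elimination of O1 is possible, and the acetoxy-substituted C2 aryl should resist acid ionisation of C2–O1 during the short exposure.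

Step 9
Reactants: 14 4-[(2R,3S)-6-(benzyloxy)-3-[3,5-bis(benzyloxy)phenyl]-4-{2-[4-(benzyloxy)phenyl]ethyl}-3-formyl-2,3-dihydro-1-benzofuran-2-yl]phenyl acetate
Product: 15 4-[(2S,3R)-6-(benzyloxy)-3-[3,5-bis(benzyloxy)phenyl]-4-{2-[4-(benzyloxy)phenyl]ethyl}-2,3-dihydro-1-benzofuran-2-yl]phenyl acetate (cis)
Conditions: RhCl(PPh3)3 (1.1 equiv), PhCN, 130 °C, argon
Reagents that add atoms: none
Why: Tsuji–Wilkinson decarbonylation: oxidative addition of the formyl C–H bond to monovalent rhodium, CO extrusion and C–H reductive elimination are expected to proceed with retention at C3, so hydrogen takes the place of the formyl group trans to the C2 aryl and the two aryl groups stay cis.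

Step 10
Reactants: 15 4-[(2S,3R)-6-(benzyloxy)-3-[3,5-bis(benzyloxy)phenyl]-4-{2-[4-(benzyloxy)phenyl]ethyl}-2,3-dihydro-1-benzofuran-2-yl]phenyl acetate
Product: 17 5-[(2S,3R)-6-hydroxy-2-(4-hydroxyphenyl)-4-[2-(4-hydroxyphenyl)ethyl]-2,3-dihydro-1-benzofuran-3-yl]benzene-1,3-diol (target), via tetraphenol acetate 16 (not isolated)
Conditions: H2 (1 atm), Pd/C, EtOAc–MeOH, rt; filtration; then NH3, MeOH, 0 °C
Reagents that add atoms: none
Why: Catalytic hydrogenolysis should remove the four aryl benzyl ethers well before the cyclic benzylic C2–O1 ether is attacked (uptake is monitored); ammonolysis of the aryl acetate in methanol then frees the last phenol without generating enough phenoxide to open C2–O1, and no stereocentre is touched.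

## Compound list

1 | dihydroresveratrol, 5-[2-(4-hydroxyphenyl)ethyl]benzene-1,3-diol | Oc1ccc(CCc2cc(O)cc(O)c2)cc1 | starting material
2 | 2,4-dihydroxy-6-[2-(4-hydroxyphenyl)ethyl]benzaldehyde | O=Cc1c(O)cc(O)cc1CCc1ccc(O)cc1 | intermediate
3 | 4-(benzyloxy)-6-{2-[4-(benzyloxy)phenyl]ethyl}-2-hydroxybenzaldehyde | O=Cc1c(O)cc(OCc2ccccc2)cc1CCc1ccc(OCc2ccccc2)cc1 | intermediate
4 | (3,5-dihydroxyphenyl)acetic acid | OC(=O)Cc1cc(O)cc(O)c1 | starting material
5 | benzyl [3,5-bis(benzyloxy)phenyl]acetate | O=C(Cc1cc(OCc2ccccc2)cc(OCc2ccccc2)c1)OCc1ccccc1 | intermediate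
6 | [3,5-bis(benzyloxy)phenyl]acetic acid | OC(=O)Cc1cc(OCc2ccccc2)cc(OCc2ccccc2)c1 | intermediate
7 | 7-(benzyloxy)-3-[3,5-bis(benzyloxy)phenyl]-5-{2-[4-(benzyloxy)phenyl]ethyl}-2H-chromen-2-one | O=C1Oc2cc(OCc3ccccc3)cc(CCc3ccc(OCc4ccccc4)cc3)c2C=C1c1cc(OCc2ccccc2)cc(OCc2ccccc2)c1 | intermediate
8 | 7-(benzyloxy)-3-[3,5-bis(benzyloxy)phenyl]-5-{2-[4-(benzyloxy)phenyl]ethyl}-2H-chromen-2-ol (racemic lactol) | OC1Oc2cc(OCc3ccccc3)cc(CCc3ccc(OCc4ccccc4)cc3)c2C=C1c1cc(OCc2ccccc2)cc(OCc2ccccc2)c1 | intermediate
9 | 7-(benzyloxy)-3-[3,5-bis(benzyloxy)phenyl]-5-{2-[4-(benzyloxy)phenyl]ethyl}-2-ethoxy-2H-chromene (racemic) | CCOC1Oc2cc(OCc3ccccc3)cc(CCc3ccc(OCc4ccccc4)cc3)c2C=C1c1cc(OCc2ccccc2)cc(OCc2ccccc2)c1 | intermediate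
10 | 4-acetoxyphenylboronic acid | CC(=O)Oc1ccc(B(O)O)cc1 | starting material
11 | diethyl (4-acetoxyphenyl)boronate | CCOB(OCC)c1ccc(OC(C)=O)cc1 | intermediate
12 | 4-[(2R)-7-(benzyloxy)-3-[3,5-bis(benzyloxy)phenyl]-5-{2-[4-(benzyloxy)phenyl]ethyl}-2H-chromen-2-yl]phenyl acetate | C(c1ccccc1)Oc1ccc(CCc2cc(OCc4ccccc4)cc3c2C=C(c2cc(OCc4ccccc4)cc(OCc4ccccc4)c2)[C@@H](c2ccc(OC(C)=O)cc2)O3)cc1 | intermediate
13 | 4-[(2R,3S)-6-(benzyloxy)-3-[3,5-bis(benzyloxy)phenyl]-4-{2-[4-(benzyloxy)phenyl]ethyl}-3-(dimethoxymethyl)-2,3-dihydro-1-benzofuran-2-yl]phenyl acetate | C(c1ccccc1)Oc1ccc(CCc2cc(OCc4ccccc4)cc3c2[C@@](C(OC)OC)(c2cc(OCc4ccccc4)cc(OCc4ccccc4)c2)[C@@H](c2ccc(OC(C)=O)cc2)O3)cc1 | intermediate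
14 | 4-[(2R,3S)-6-(benzyloxy)-3-[3,5-bis(benzyloxy)phenyl]-4-{2-[4-(benzyloxy)phenyl]ethyl}-3-formyl-2,3-dihydro-1-benzofuran-2-yl]phenyl acetate | C(c1ccccc1)Oc1ccc(CCc2cc(OCc4ccccc4)cc3c2[C@@](C=O)(c2cc(OCc4ccccc4)cc(OCc4ccccc4)c2)[C@@H](c2ccc(OC(C)=O)cc2)O3)cc1 | intermediate
15 | 4-[(2S,3R)-6-(benzyloxy)-3-[3,5-bis(benzyloxy)phenyl]-4-{2-[4-(benzyloxy)phenyl]ethyl}-2,3-dihydro-1-benzofuran-2-yl]phenyl acetate | C(c1ccccc1)Oc1ccc(CCc2cc(OCc4ccccc4)cc3c2[C@@H](c2cc(OCc4ccccc4)cc(OCc4ccccc4)c2)[C@@H](c2ccc(OC(C)=O)cc2)O3)cc1 | intermediate
16 | 4-[(2S,3R)-3-(3,5-dihydroxyphenyl)-6-hydroxy-4-[2-(4-hydroxyphenyl)ethyl]-2,3-dihydro-1-benzofuran-2-yl]phenyl acetate | Oc1ccc(CCc2cc(O)cc3c2[C@@H](c2cc(O)cc(O)c2)[C@@H](c2ccc(OC(C)=O)cc2)O3)cc1 | intermediate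
17 | 5-[(2S,3R)-6-hydroxy-2-(4-hydroxyphenyl)-4-[2-(4-hydroxyphenyl)ethyl]-2,3-dihydro-1-benzofuran-3-yl]benzene-1,3-diol | Oc1ccc(CCc2cc(O)cc3c2[C@@H](c2cc(O)cc(O)c2)[C@@H](c2ccc(O)cc2)O3)cc1 | target

## Step count and least certain steps

Total step count: 10. Longest linear sequence: 9 steps (steps 1, 2, 4, 5, 6, 7, 8, 9, 10 from compound 1); step 3 is a one-step side branch.

Step 7 (key step).
- What may go wrong: the reaction class is established for chromenes, but a C3-aryl substrate that must form a quaternary centre is untested. The most likely failures are: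
  - hydride loss from C2 with aromatisation of the pyran ring;
  - methoxy participation in place of contraction, because peri strain between the C5 chain and a pseudoequatorial C4 methoxy disfavours the conformer needed for the shift;
  - shift of the C2 aryl to C3;
  - ionisation at C3 before the shift, with erosion of the C3 configuration;
  - attack of the trivalent iodine reagent on the bis(benzyloxy)phenyl ring.
- Fallback (sets out from 3, returns at 17): C2–C3 is formed by carbene C–H insertion. The free hydroxyl of 3 is alkylated with 4-(benzyloxy)benzyl chloride (K2CO3, KI, DMF) to the ether aldehyde F1. Addition of [3,5-bis(benzyloxy)phenyl]magnesium bromide F2 (from the aryl bromide and Mg in THF) gives the diarylmethanol F3. Oxidation with Dess–Martin periodinane gives the diaryl ketone F4, and hydrazine hydrate with AcOH in hot ethanol gives the hydrazone F5. MnO2 in CH2Cl2 at 0 °C gives the diaryldiazomethane F6. With Rh2(R-PTAD)4 or its antipode (a divalent rhodium carboxylate, 1 mol %), F6 should undergo 1,5 C–H insertion into the O–CH2Ar group to the cis penta-O-benzyl ether F7. Hydrogenolysis (H2, Pd/C) then gives 17.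

Step 6.
- What may go wrong: slow aryl transfer to a strongly stabilised, C3-substituted benzopyrylium ion from a boronate of only moderate nucleophilicity; poor facial selectivity because the C3 aryl sits next to the reacting carbon; attack at C4; hydride transfer from product to cation.
- Fallback (sets out from 9, returns at 12): racemic base-free coupling of 9 with 10 under Ni(cod)2/PPh3 (zerovalent nickel) to the racemic chromene F8, followed by preparative chiral SFC to isolate 12.

Step 9.
- What may go wrong: sluggish oxidative addition at the very hindered formyl group; β-hydride loss from C2 with aromatisation to the benzofuran; partial homolysis of the benzylic rhodium–carbon bond with epimerisation at C3.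
- Fallback (sets out from 14, returns at 15): thiol-catalysed radical-chain decarbonylation (tert-dodecanethiol, AIBN, chlorobenzene, heat). The thiyl radical abstracts the formyl hydrogen, the acyl radical loses CO, and the stabilised C3 radical takes hydrogen from the thiol on the face away from the C2 aryl, which again gives the cis compound. No new compound is formed.

Step 2.
- What may go wrong: over-alkylation of the chelated hydroxyl or incomplete alkylation of the remote phenol, since the acidity order and the nucleophilicity order of the three phenols differ.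
- Fallback (sets out from 2, returns at 3): exhaustive benzylation (excess BnBr, K2CO3, DMF) to the tribenzyl ether aldehyde F9, then chelation-controlled removal of the benzyl group ortho to the formyl group with MgBr2·OEt2 in toluene–ether.

Step 10.
- What may go wrong: hydrogenolytic opening of the benzylic C2–O1 bond on prolonged exposure; quinone-methide epimerisation at C2 if the ammonolysis is run too warm or too long.
- Fallback (sets out from 15, returns at 16): non-reductive debenzylation with BCl3 and pentamethylbenzene in CH2Cl2 at −78 °C, done while the acetate still deactivates the C2 aryl, followed by the same ammonolysis to 17. No new compound is formed.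

## Further compounds

F1 | step 7 | 4-(benzyloxy)-2-{[4-(benzyloxy)benzyl]oxy}-6-{2-[4-(benzyloxy)phenyl]ethyl}benzaldehyde | O=Cc1c(OCc2ccc(OCc3ccccc3)cc2)cc(OCc2ccccc2)cc1CCc1ccc(OCc2ccccc2)cc1
F2 | step 7 | [3,5-bis(benzyloxy)phenyl]magnesium bromide | Br[Mg]c1cc(OCc2ccccc2)cc(OCc2ccccc2)c1
F3 | step 7 | [4-(benzyloxy)-2-{[4-(benzyloxy)benzyl]oxy}-6-{2-[4-(benzyloxy)phenyl]ethyl}phenyl][3,5-bis(benzyloxy)phenyl]methanol (racemic) | OC(c1cc(OCc2ccccc2)cc(OCc2ccccc2)c1)c1c(OCc2ccc(OCc3ccccc3)cc2)cc(OCc2ccccc2)cc1CCc1ccc(OCc2ccccc2)cc1
F4 | step 7 | [4-(benzyloxy)-2-{[4-(benzyloxy)benzyl]oxy}-6-{2-[4-(benzyloxy)phenyl]ethyl}phenyl][3,5-bis(benzyloxy)phenyl]methanone | O=C(c1cc(OCc2ccccc2)cc(OCc2ccccc2)c1)c1c(OCc2ccc(OCc3ccccc3)cc2)cc(OCc2ccccc2)cc1CCc1ccc(OCc2ccccc2)cc1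
F5 | step 7 | hydrazone of ketone F4 | NN=C(c1cc(OCc2ccccc2)cc(OCc2ccccc2)c1)c1c(OCc2ccc(OCc3ccccc3)cc2)cc(OCc2ccccc2)cc1CCc1ccc(OCc2ccccc2)cc1
F6 | step 7 | diaryldiazomethane derived from F5 | [N-]=[N+]=C(c1cc(OCc2ccccc2)cc(OCc2ccccc2)c1)c1c(OCc2ccc(OCc3ccccc3)cc2)cc(OCc2ccccc2)cc1CCc1ccc(OCc2ccccc2)cc1
F7 | step 7 | (2S,3R)-6-(benzyloxy)-3-[3,5-bis(benzyloxy)phenyl]-2-[4-(benzyloxy)phenyl]-4-{2-[4-(benzyloxy)phenyl]ethyl}-2,3-dihydro-1-benzofuran | C(c1ccccc1)Oc1ccc(CCc2cc(OCc4ccccc4)cc3c2[C@@H](c2cc(OCc4ccccc4)cc(OCc4ccccc4)c2)[C@@H](c2ccc(OCc4ccccc4)cc2)O3)cc1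
F8 | step 6 | racemic 4-[7-(benzyloxy)-3-[3,5-bis(benzyloxy)phenyl]-5-{2-[4-(benzyloxy)phenyl]ethyl}-2H-chromen-2-yl]phenyl acetate | C(c1ccccc1)Oc1ccc(CCc2cc(OCc4ccccc4)cc3c2C=C(c2cc(OCc4ccccc4)cc(OCc4ccccc4)c2)C(c2ccc(OC(C)=O)cc2)O3)cc1
F0 | step 9 | none | none
F9 | step 2 | 2,4-bis(benzyloxy)-6-{2-[4-(benzyloxy)phenyl]ethyl}benzaldehyde | O=Cc1c(OCc2ccccc2)cc(OCc2ccccc2)cc1CCc1ccc(OCc2ccccc2)cc1
F0 | step 10 | none | none
A1 | alternative 1 | (2S,3R)-3-[3,5-bis(benzyloxy)phenyl]-2-[4-(benzyloxy)phenyl]-4-{2-[4-(benzyloxy)phenyl]ethyl}-6-(4,4,5,5-tetramethyl-1,3,2-dioxaborolan-2-yl)-2,3-dihydro-1-benzofuran | C(c1ccccc1)Oc1ccc(CCc2cc(B4OC(C)(C)C(C)(C)O4)cc3c2[C@@H](c2cc(OCc4ccccc4)cc(OCc4ccccc4)c2)[C@@H](c2ccc(OCc4ccccc4)cc2)O3)cc1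
A2 | alternative 1 | ethynyl ether of 2-[3,5-bis(benzyloxy)phenyl]-1-[4-(benzyloxy)phenyl]-6-[4-(benzyloxy)phenyl]hex-3-yn-1-ol, configured for the cis product | C(c1ccccc1)Oc1ccc(CCC#C[C@@H](c2cc(OCc3ccccc3)cc(OCc3ccccc3)c2)[C@@H](c2ccc(OCc3ccccc3)cc2)OC#C)cc1
A3 | alternative 1 | ethynylboronic acid pinacol ester | C#CB1OC(C)(C)C(C)(C)O1
A4 | alternative 2 | cis-4-[3,5-bis(benzyloxy)phenyl]-5-[4-(benzyloxy)phenyl]dihydrofuran-2(3H)-one | O=C1C[C@@H](c2cc(OCc3ccccc3)cc(OCc3ccccc3)c2)[C@@H](c2ccc(OCc3ccccc3)cc2)O1
A5 | alternative 2 | (E)-3-[3,5-bis(benzyloxy)phenyl]acrylaldehyde | O=C/C=C/c1cc(OCc2ccccc2)cc(OCc2ccccc2)c1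
A6 | alternative 2 | 4-(benzyloxy)benzaldehyde | O=Cc1ccc(OCc2ccccc2)cc1
A7 | alternative 3 | penta-O-benzyl ether of the target (cis, 2S,3R) | C(c1ccccc1)Oc1ccc(CCc2cc(OCc4ccccc4)cc3c2[C@@H](c2cc(OCc4ccccc4)cc(OCc4ccccc4)c2)[C@@H](c2ccc(OCc4ccccc4)cc2)O3)cc1
A8 | alternative 3 | hydrazone of [4-(benzyloxy)-2-{[4-(benzyloxy)benzyl]oxy}-6-{2-[4-(benzyloxy)phenyl]ethyl}phenyl][3,5-bis(benzyloxy)phenyl]methanone | NN=C(c1cc(OCc2ccccc2)cc(OCc2ccccc2)c1)c1c(OCc2ccc(OCc3ccccc3)cc2)cc(OCc2ccccc2)cc1CCc1ccc(OCc2ccccc2)cc1
A9 | alternative 3 | diaryldiazomethane derived from A8 | [N-]=[N+]=C(c1cc(OCc2ccccc2)cc(OCc2ccccc2)c1)c1c(OCc2ccc(OCc3ccccc3)cc2)cc(OCc2ccccc2)cc1CCc1ccc(OCc2ccccc2)cc1
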